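## The problem

Compound 19 is a bicyclo[3.2.1]octan-8-one. With C1 as the allyl-bearing bridgehead, C2 the methylene, C3 (OMe), C4 (OH), C5 the methoxy-bearing bridgehead, C6 (aryl), C7 (methyl) and C8 the ketone, a cyclopentanone (C1–C8–C5–C6–C7) and a six-membered ring (C1–C2–C3–C4–C5–C8) share the unit C1–C8–C5. There are six stereocentres (1R,3S,4S,5S,6S,7R), two of them fully substituted carbons flanking the ketone. The C6 aryl group is exo (syn to C8) and trans to the endo C7 methyl; on the chair of the six-membered ring the C3 methoxy group is equatorial and the C4 hydroxyl axial, syn to the C8 carbonyl. C6 and C7 have to be set together, C7 can then direct the adjacent C1, and a tether from C1 can only reach one face of C5. A purchased C3 centre turns the absolute sense of the ring-forming step into a diastereoselection, so only C4 rests on the organisation of a transition state. The C4–C5–C8 β-hydroxy ketone can undergo retro-aldol cleavage, the terminal alkene rules out late hydrogenation, ozonolysis or hydroboration, and the electron-rich arene with its benzylic C6–H limits oxidants and strong electrophiles. The enabling feature is twofold: C4–C5 is an aldol bond whose donor C5 is the only enolisable carbon of the ketone, and cutting it leaves a cyclopentanone with trans aryl and methyl groups beside an allylated quaternary C1. That is the pattern left by conrotatory 4π closure of a cross-conjugated dienone followed by capture of the oxyallyl cation at C1.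

## Retrosynthesis

**C4–C5 (aldol).** Cutting the β-hydroxy ketone bond of 19 gives keto-aldehyde 18. The other bonds of the six-membered ring (C2–C3, C3–C4, C1–C2) have no such natural polarity, and this cut removes two stereocentres (C4, C5) and the bridged ring at once. The forward reaction must enolise only at C5 (C1 is quaternary), attack from the face of C5 that carries the tether, and place the new hydroxyl axial, which calls for a metal bridging the enolate and aldehyde oxygens. The aldehyde is carried as the silyl ether 16 and released through alcohol 17.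

**C6–C7 and C1–allyl (key step).** Cyclopentanone 16 is opened to the acyclic dienone 13 and allyltrimethylsilane 14. Allylating a preformed cyclopentanone would face a C1/C5 regiochemistry problem and would still need the ring and its trans aryl/methyl pair. The electrocyclisation instead makes the ring, two skeletal bonds and three stereocentres from a precursor with one stereocentre. The forward reaction must conrotate in one absolute sense, capture the cation at C1 and not at the methoxy-bearing C5, and do so anti to the C7 methyl.

**C5=C6 (aldol condensation).** Dienone 13 is cut at the aryl-bearing double bond to methoxymethyl ketone 9 and aldehyde 10, by way of aldol 11 and its mesylate 12. An olefination with a phosphonate would be one step shorter but gives α-alkoxy enones with less dependable geometry; elimination under equilibrating conditions should favour the isomer with aryl anti to the carbonyl. Ketone 9 has a single sp3 α-carbon, so the enolate is unambiguous.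

**C8–C5 and the C3 methyl ether.** Ketone 9 comes from Weinreb amide 8 by addition of a methoxymethyl anion. Amide 8 is the O-methylated form of hydroxy amide 7, which is the ring-opened form of lactone 6. The lactone supplies C8, C1–C4 and the C3 oxygen in one piece, and its ring oxygen becomes the C3 methoxy group without touching the C–O bond.

**C1=C7 (aldol condensation on the lactone).** Ethylidene lactone 6 is cut to lactone 2 and acetaldehyde 3 (through aldol 4 and mesylate 5). The lactone has one α-position and the ring favours the E alkene, which puts the methyl anti to the carbonyl as the electrocyclisation requires. Lactone 2 is the silyl ether of the chiral-pool lactone 1, whose (S) centre maps directly onto C3.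

## Roads not taken

**Alternative 1:** ring-closing metathesis. The six-membered ring of the bicyclic alkene A1 would be cut at C3=C4, back to a cyclopentanone A2 that carries an allyl and a 2-bromoallyl group on C1 and a vinyl and a methoxy group on C5, allyl and vinyl cis. Second-generation Grubbs catalyst would close the ring; the bromoalkene is inert to metathesis and masks the final allyl group.
- Merits: the closure is reliable and has no stereochemical demand, and it avoids an enolisable α-alkoxy aldehyde. In this respect it is better than the aldol of the chosen plan.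
- Weak points: A2 needs two quaternary centres bearing three different alkenyl groups, and placing both a vinyl and a methoxy group on C5 cis to the C1 allyl is not a standard operation. After A1 three more selective operations remain: dihydroxylation of the ring alkene beside a bromoalkene, methylation of the C3 hydroxyl in preference to the C4 hydroxyl, and removal of bromine. C3 would be made late instead of bought, and the absolute configuration would still have to come from the synthesis of the cyclopentanone.
- Comparison: the chosen plan answers the more reliable closure with both oxygens, correctly differentiated, carried from step 5, and with a shorter end game.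

**Alternative 2:** enone–alkene photocycloaddition, then ring expansion. The cut is C1–C7 and C8–C6 of the cyclobutane in photoadduct A3, reached from the triplet state of silyloxy enone A4 and (E)-isoelemicin A5. An α-ketol-type shift of C6 from C8 to the C5 carbonyl would then expand the four-membered ring to the cyclopentanone.
- Merits: two C–C bonds and the quaternary C1 form in one convergent step from simple partners, the allyl group is in place from the start, and relief of ring strain drives the shift. Because the allyl group is preinstalled, this road has no regiochemistry-of-capture question, which is an advantage over the chosen plan.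
- Weak points: the triplet cycloaddition is stepwise, so the alkene geometry of A5 need not be retained and the trans aryl/methyl pair is not guaranteed. The head-to-head orientation is not assured, and facial selectivity rests on one remote methoxy group. After the shift C5 carries a tertiary hydroxyl that must be methylated on an α-ketol prone to the reverse shift, and C4 is a bare methylene whose hydroxyl would have to be introduced before the shift.
- Comparison: the chosen plan sets against the convergency a concerted conrotation for the trans pair and an aldol that delivers the C4 and C5 oxygen pattern directly.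

**Alternative 3:** Prins–pinacol cascade. The cut is C2–C3 together with the return of C7 from C1 to C8, leading to the alkenyl cyclobutanol acetal A7. SnCl4 would ionise the acetal, the 1,1-disubstituted alkene would close the six-membered ring through C2, and the tertiary cation at C1 would pull C7 over from the carbinol carbon, giving the silyl ether A6.
- Merits: the bridged skeleton, the quaternary C1 and the C3 centre (equatorial through a chair) form in one step, and A6 is one desilylation from 19. This is a shorter and safer end game than the three steps of the chosen plan, and it has neither an enolisable aldehyde nor a capture-regiochemistry risk.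
- Weak points: A7 is a cyclobutanol with four contiguous ring stereocentres, two of them fully substituted, plus the C4 centre set in an open chain next to a quaternary carbon. Making it is harder than the problem it solves. Migration of C5 instead of C7 is a possible diversion.
- Comparison: the chosen plan sets against the better end game an acyclic key-step precursor with one stereocentre, reached in eight conventional steps.

Key step: step 9

Assumption: lactone 1, aldehydes 3 and 10, silane 14 and all reagents are taken as commercial. The chiral acid of step 9 is used as the enantiomer matched to the required sense of conrotation.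

## Route

Step 1
Reactants: 1 (S)-5-(hydroxymethyl)dihydrofuran-2(3H)-one
Product: 2 (S)-5-{[(triisopropylsilyl)oxy]methyl}dihydrofuran-2(3H)-one
Conditions: i-Pr3SiCl, imidazole, DMF, 0 °C → rt
Reagents that add atoms: chlorotriisopropylsilane, CC(C)[Si](Cl)(C(C)C)C(C)C
Why: Standard silylation of a primary alcohol; the stereocentre (future C3) is untouched, and the triisopropylsilyl ether is chosen to survive strong bases and the acidic key step.

Step 2
Reactants: 2 (S)-5-{[(triisopropylsilyl)oxy]methyl}dihydrofuran-2(3H)-one; 3 acetaldehyde
Product: 4 (5S)-3-(1-hydroxyethyl)-5-{[(triisopropylsilyl)oxy]methyl}dihydrofuran-2(3H)-one (mixture of diastereomers at C3 and the carbinol carbon)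
Conditions: LiN(i-Pr)2, THF, −78 °C; then 3, −78 °C; aq. NH4Cl
Reagents that add atoms: none
Why: Aldol addition of the lactone lithium enolate, which can form only at the single α-carbon (future C1); the two new centres are removed in step 3, so their configuration is irrelevant.

Step 3
Reactants: 4 (5S)-3-(1-hydroxyethyl)-5-{[(triisopropylsilyl)oxy]methyl}dihydrofuran-2(3H)-one
Product: 6 (S,E)-3-ethylidene-5-{[(triisopropylsilyl)oxy]methyl}dihydrofuran-2(3H)-one, via secondary mesylate 5 (not isolated)
Conditions: MsCl, Et3N, CH2Cl2, 0 °C; then DBU, 0 °C → rt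
Reagents that add atoms: none
Why: Mesylation and E1cB elimination should give the thermodynamically preferred (E)-alkylidene lactone, with the methyl anti to the carbonyl as the later conrotation requires. Short exposure to DBU is planned so that the alkene does not move into the ring.

Step 4
Reactants: 6 (S,E)-3-ethylidene-5-{[(triisopropylsilyl)oxy]methyl}dihydrofuran-2(3H)-one
Product: 7 (2E,4S)-2-ethylidene-4-hydroxy-N-methoxy-N-methyl-5-[(triisopropylsilyl)oxy]pentanamide
Conditions: MeNHOMe·HCl, AlMe3, CH2Cl2, 0 °C → rt; aq. potassium sodium tartrate
Reagents that add atoms: N,O-dimethylhydroxylamine hydrochloride, CNOC.Cl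
Why: Aminolysis of the lactone by the aluminium amide (Weinreb amide formation) frees the C3 hydroxyl; the trisubstituted, α-branched alkene should resist conjugate addition. The crude hydroxy amide is taken on at once to avoid re-lactonisation.

Step 5
Reactants: 7 (2E,4S)-2-ethylidene-4-hydroxy-N-methoxy-N-methyl-5-[(triisopropylsilyl)oxy]pentanamide
Product: 8 (2E,4S)-2-ethylidene-N,4-dimethoxy-N-methyl-5-[(triisopropylsilyl)oxy]pentanamide
Conditions: Me3OBF4, 1,8-bis(dimethylamino)naphthalene, CH2Cl2, 0 °C → rt
Reagents that add atoms: trimethyloxonium tetrafluoroborate, C[O+](C)C.F[B-](F)(F)F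
Why: O-Methylation with Meerwein's salt and a non-nucleophilic base forms no alkoxide, so neither re-lactonisation nor 1,2-silyl migration is expected; the C–O bond of the stereocentre is not broken.

Step 6
Reactants: 8 (2E,4S)-2-ethylidene-N,4-dimethoxy-N-methyl-5-[(triisopropylsilyl)oxy]pentanamide
Product: 9 (3E,5S)-3-ethylidene-1,5-dimethoxy-6-[(triisopropylsilyl)oxy]hexan-2-one
Conditions: Bu3SnCH2OMe, n-BuLi, THF, −78 °C; then 8, −78 °C; aq. NH4Cl
Reagents that add atoms: tributyl(methoxymethyl)stannane (as its lithium derivative), CCCC[Sn](CCCC)(CCCC)COC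
Why: Tin–lithium exchange gives (methoxymethyl)lithium, which adds once to the Weinreb amide through the chelated tetrahedral intermediate; 1,2-addition is expected for an organolithium on this α-branched, β-substituted unsaturated amide, and the alkene geometry is retained.

Step 7
Reactants: 9 (3E,5S)-3-ethylidene-1,5-dimethoxy-6-[(triisopropylsilyl)oxy]hexan-2-one; 10 3,4,5-trimethoxybenzaldehyde
Product: 11 (4E,6S)-4-ethylidene-1-hydroxy-2,6-dimethoxy-7-[(triisopropylsilyl)oxy]-1-(3,4,5-trimethoxyphenyl)heptan-3-one (mixture of diastereomers at C1 and C2)
Conditions: LiN(i-Pr)2, THF, −78 °C; then 10, −78 °C; aq. NH4Cl at −78 °C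
Reagents that add atoms: none
Why: Kinetic deprotonation at the methoxymethyl carbon, the only sp3 α-carbon, gives a chelated enolate for a directed aldol addition to the non-enolisable aldehyde; the new centres are removed in step 8.

Step 8
Reactants: 11 (4E,6S)-4-ethylidene-1-hydroxy-2,6-dimethoxy-7-[(triisopropylsilyl)oxy]-1-(3,4,5-trimethoxyphenyl)heptan-3-one
Product: 13 (1Z,4E,6S)-4-ethylidene-2,6-dimethoxy-7-[(triisopropylsilyl)oxy]-1-(3,4,5-trimethoxyphenyl)hept-1-en-3-one, via benzylic mesylate 12 (not isolated)
Conditions: MsCl, Et3N, CH2Cl2, 0 °C; then DBU, 0 °C → rt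
Reagents that add atoms: none
Why: The electron-rich benzylic mesylate should eliminate readily (E1cB) to the more stable (Z)-2-methoxy enone, in which the aryl group is anti to the carbonyl and conjugated with it. Both β-substituents of the dienone then point away from the carbonyl.

Step 9
Reactants: 13 (1Z,4E,6S)-4-ethylidene-2,6-dimethoxy-7-[(triisopropylsilyl)oxy]-1-(3,4,5-trimethoxyphenyl)hept-1-en-3-one; 14 allyltrimethylsilane
Product: 16 (2R,3R,4S,5S)-2-allyl-5-methoxy-2-[(2S)-2-methoxy-3-(triisopropylsilyloxy)propyl]-3-methyl-4-(3,4,5-trimethoxyphenyl)cyclopentan-1-one (C5 epimerisable, drawn trans to aryl), via trimethylsilyl enol ether 15 (not isolated)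
Conditions: 14 (3 equiv), 3,3′-bis(2,4,6-triisopropylphenyl)-1,1′-binaphthyl-2,2′-diyl N-(trifluoromethylsulfonyl)phosphoramide (10 mol%, the enantiomer that delivers 16), toluene, −40 → −20 °C; then 1 M HCl, THF, 0 °C
Reagents that add atoms: none
Why: Proposed new method: the strong chiral acid is expected to be silylated by 14 (propene lost), and the resulting chiral silyl Lewis acid should O-silylate the C8 carbonyl of 13 to a 3-silyloxypentadienyl cation paired with the chiral phosphoramide anion. Thermal conrotatory 4π electrocyclisation, the only ring closure (five-membered), bonds C6 to C7; since aryl and methyl are both anti to the carbonyl in the (1Z,4E)-dienone, conrotation must place them trans. The sense of conrotation, and with it the absolute configuration of C6 and C7 relative to the purchased C3 centre, is left to the chiral counter-anion, because C3 is too remote to bias it. Silane 14 then captures the 2-silyloxyallyl cation at C1 on the face anti to the adjacent C7 methyl, which fixes the quaternary centre; transfer of Me3Si from the β-silyl cation to the anion closes the cycle and leaves enol ether 15, hydrolysed on work-up to 16 (C5 forms as a mixture and is erased in step 12). The step needs capture at C1 and not at C5: attack at C1 keeps the methoxy group on the enol ether double bond (a vinylogous, Sakurai-type addition to an unsaturated oxocarbenium ion) and C5 is screened by the aryl-bearing C6, but this preference is not secured. Closest known reaction types: BF3·OEt2-promoted interrupted Nazarov allylation of divinyl ketones with allylsilanes, chiral N-triflyl phosphoramide-catalysed Nazarov cyclisation of α-alkoxy divinyl ketones, and counter-anion-directed Hosomi–Sakurai allylation by silylated chiral acids.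

Step 10
Reactants: 16 (2R,3R,4S,5S)-2-allyl-5-methoxy-2-[(2S)-2-methoxy-3-(triisopropylsilyloxy)propyl]-3-methyl-4-(3,4,5-trimethoxyphenyl)cyclopentan-1-one
Product: 17 (2R,3R,4S,5S)-2-allyl-2-[(2S)-3-hydroxy-2-methoxypropyl]-5-methoxy-3-methyl-4-(3,4,5-trimethoxyphenyl)cyclopentan-1-one
Conditions: Bu4NF, AcOH, THF, 0 °C → rt
Reagents that add atoms: none
Why: Fluoride cleavage of the primary silyl ether, buffered with acetic acid to keep the medium near neutral; epimerisation at C5 would be harmless.

Step 11
Reactants: 17 (2R,3R,4S,5S)-2-allyl-2-[(2S)-3-hydroxy-2-methoxypropyl]-5-methoxy-3-methyl-4-(3,4,5-trimethoxyphenyl)cyclopentan-1-one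
Product: 18 (2S)-3-[(1R,2R,3S,4S)-1-allyl-4-methoxy-2-methyl-5-oxo-3-(3,4,5-trimethoxyphenyl)cyclopentyl]-2-methoxypropanal
Conditions: Dess–Martin periodinane, NaHCO3, CH2Cl2, 0 °C → rt
Reagents that add atoms: none
Why: Dess–Martin oxidation of the primary alcohol stops at the aldehyde and leaves the alkene and the arene alone. The α-methoxy aldehyde is used without chromatography to protect the C3 centre.

Step 12
Reactants: 18 (2S)-3-[(1R,2R,3S,4S)-1-allyl-4-methoxy-2-methyl-5-oxo-3-(3,4,5-trimethoxyphenyl)cyclopentyl]-2-methoxypropanal
Product: 19 (1R,3S,4S,5S,6S,7R)-1-allyl-4-hydroxy-3,5-dimethoxy-7-methyl-6-(3,4,5-trimethoxyphenyl)bicyclo[3.2.1]octan-8-one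
Conditions: MgBr2·OEt2, i-Pr2NEt, CH2Cl2, −20 → 0 °C; pH 7 buffer
Reagents that add atoms: none
Why: Soft enolisation of the magnesium-chelated α-methoxy ketone can occur only at C5, and the intramolecular aldol (6-(enolendo)-exo-trig) can reach C5 only from the face carrying the tether, which sets C5. Magnesium bridging the enolate and aldehyde oxygens in a chair transition state should place the C4 oxygen axial, syn to C8=O, with the C3 methoxy equatorial.

## Compound list

1 | (S)-5-(hydroxymethyl)dihydrofuran-2(3H)-one | O=C1CC[C@@H](CO)O1 | starting material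
2 | (S)-5-{[(triisopropylsilyl)oxy]methyl}dihydrofuran-2(3H)-one | O=C1CC[C@@H](CO[Si](C(C)C)(C(C)C)C(C)C)O1 | intermediate
3 | acetaldehyde | CC=O | starting material
4 | (5S)-3-(1-hydroxyethyl)-5-{[(triisopropylsilyl)oxy]methyl}dihydrofuran-2(3H)-one (diastereomer mixture) | CC(O)C1C[C@@H](CO[Si](C(C)C)(C(C)C)C(C)C)OC1=O | intermediate
5 | methanesulfonate of 4 (diastereomer mixture, not isolated) | CC(OS(C)(=O)=O)C1C[C@@H](CO[Si](C(C)C)(C(C)C)C(C)C)OC1=O | intermediate
6 | (S,E)-3-ethylidene-5-{[(triisopropylsilyl)oxy]methyl}dihydrofuran-2(3H)-one | C/C=C1\C[C@@H](CO[Si](C(C)C)(C(C)C)C(C)C)OC1=O | intermediate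
7 | (2E,4S)-2-ethylidene-4-hydroxy-N-methoxy-N-methyl-5-[(triisopropylsilyl)oxy]pentanamide | C/C=C(\C[C@H](O)CO[Si](C(C)C)(C(C)C)C(C)C)C(=O)N(C)OC | intermediate
8 | (2E,4S)-2-ethylidene-N,4-dimethoxy-N-methyl-5-[(triisopropylsilyl)oxy]pentanamide | C/C=C(\C[C@H](OC)CO[Si](C(C)C)(C(C)C)C(C)C)C(=O)N(C)OC | intermediate
9 | (3E,5S)-3-ethylidene-1,5-dimethoxy-6-[(triisopropylsilyl)oxy]hexan-2-one | C/C=C(\C[C@H](OC)CO[Si](C(C)C)(C(C)C)C(C)C)C(=O)COC | intermediate
10 | 3,4,5-trimethoxybenzaldehyde | COc1cc(C=O)cc(OC)c1OC | starting material
11 | (4E,6S)-4-ethylidene-1-hydroxy-2,6-dimethoxy-7-[(triisopropylsilyl)oxy]-1-(3,4,5-trimethoxyphenyl)heptan-3-one (diastereomer mixture) | C/C=C(\C[C@H](OC)CO[Si](C(C)C)(C(C)C)C(C)C)C(=O)C(OC)C(O)c1cc(OC)c(OC)c(OC)c1 | intermediate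
12 | methanesulfonate of 11 (diastereomer mixture, not isolated) | C/C=C(\C[C@H](OC)CO[Si](C(C)C)(C(C)C)C(C)C)C(=O)C(OC)C(OS(C)(=O)=O)c1cc(OC)c(OC)c(OC)c1 | intermediate
13 | (1Z,4E,6S)-4-ethylidene-2,6-dimethoxy-7-[(triisopropylsilyl)oxy]-1-(3,4,5-trimethoxyphenyl)hept-1-en-3-one | C/C=C(\C[C@H](OC)CO[Si](C(C)C)(C(C)C)C(C)C)C(=O)/C(OC)=C/c1cc(OC)c(OC)c(OC)c1 | intermediate
14 | allyltrimethylsilane | C=CC[Si](C)(C)C | starting material
15 | {[(3S,4R,5R)-5-allyl-2-methoxy-5-[(2S)-2-methoxy-3-(triisopropylsilyloxy)propyl]-4-methyl-3-(3,4,5-trimethoxyphenyl)cyclopent-1-en-1-yl]oxy}trimethylsilane (not isolated) | C=CC[C@]1(C[C@H](OC)CO[Si](C(C)C)(C(C)C)C(C)C)C(O[Si](C)(C)C)=C(OC)[C@H](c2cc(OC)c(OC)c(OC)c2)[C@H]1C | intermediate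
16 | (2R,3R,4S,5S)-2-allyl-5-methoxy-2-[(2S)-2-methoxy-3-(triisopropylsilyloxy)propyl]-3-methyl-4-(3,4,5-trimethoxyphenyl)cyclopentan-1-one (C5 epimerisable, drawn trans to aryl) | C=CC[C@]1(C[C@H](OC)CO[Si](C(C)C)(C(C)C)C(C)C)C(=O)[C@@H](OC)[C@H](c2cc(OC)c(OC)c(OC)c2)[C@H]1C | intermediate
17 | (2R,3R,4S,5S)-2-allyl-2-[(2S)-3-hydroxy-2-methoxypropyl]-5-methoxy-3-methyl-4-(3,4,5-trimethoxyphenyl)cyclopentan-1-one | C=CC[C@]1(C[C@H](OC)CO)C(=O)[C@@H](OC)[C@H](c2cc(OC)c(OC)c(OC)c2)[C@H]1C | intermediate
18 | (2S)-3-[(1R,2R,3S,4S)-1-allyl-4-methoxy-2-methyl-5-oxo-3-(3,4,5-trimethoxyphenyl)cyclopentyl]-2-methoxypropanal | C=CC[C@]1(C[C@H](OC)C=O)C(=O)[C@@H](OC)[C@H](c2cc(OC)c(OC)c(OC)c2)[C@H]1C | intermediate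
19 | (1R,3S,4S,5S,6S,7R)-1-allyl-4-hydroxy-3,5-dimethoxy-7-methyl-6-(3,4,5-trimethoxyphenyl)bicyclo[3.2.1]octan-8-one | C=CC[C@]12C[C@H](OC)[C@H](O)[C@](OC)(C1=O)[C@H](c1cc(OC)c(OC)c(OC)c1)[C@H]2C | target

## Step count and least certain steps

Total: 12 steps. Longest linear sequence: 12 steps, from lactone 1 to 19; compounds 3, 10 and 14 enter as purchased materials.

**Step 9 (key step, proposed new method).** The most likely failure is capture of the oxyallyl cation at the wrong terminus, or its collapse by proton loss from C6 before capture. The positive charge is held largely as an oxocarbenium ion at the methoxy-bearing C5, so C5 competes with C1 for the allylsilane. Incomplete control of the sense of conrotation by the counter-anion is the second concern. The fallback makes the C1–allyl bond by enolate alkylation and uses known chemistry. Starting from 13, the same chiral acid, of whichever handedness this closure requires, used without a trap (the established catalytic asymmetric Nazarov cyclisation of α-alkoxy divinyl ketones, in CHCl3 at 0 °C) should give the 2-methoxycyclopent-2-enone F1, in which C7 is set and C5=C6 remains. Kinetic deprotonation at C1 with LiN(SiMe3)2 in THF at −78 °C and alkylation with allyl bromide, anti to the C7 methyl, would give the allylated enone F2. Conjugate reduction with Li in liquid NH3/THF at −78 °C (isoprene, then NH4Cl quench) should protonate C6 to leave the aryl trans to the C7 methyl and return the route at 16.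

**Step 12.** The most likely failure is poor facial selectivity at the aldehyde, giving the equatorial C4 alcohol, if an open transition state competes with the magnesium-bridged one. Enolisation of the aldehyde, which would epimerise C3, is the second concern. The fallback sets C4 by reduction instead of by the aldol transition state. Starting from 18, the cyclisation is run to whatever C4 mixture forms, including the 4-epimer F3. Dess–Martin oxidation converts the mixture into the 4,8-dione F4, and LiBH(s-Bu)3 in THF at −78 °C should attack the C4 carbonyl from the equatorial side, as with 2-alkoxycyclohexanones, giving the axial alcohol cis to the equatorial C3 methoxy group, that is 19. The C8 ketone, flanked by two quaternary carbons, should be left alone.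

**Step 7 (with step 8).** The most likely failure is vinylogous deprotonation or conjugate self-addition of the enone during enolate formation, followed by incomplete geometric control in the elimination. The fallback forms C5=C6 by olefination and needs no ketone enolate. Starting from 8, lithiated dimethyl (methoxymethyl)phosphonate (n-BuLi, THF, −78 °C) would give the α-methoxy β-ketophosphonate F5, and a Horner–Wadsworth–Emmons reaction with 10 (Ba(OH)2, wet THF) would return the route at 13. Any geometric mixture could be equilibrated with catalytic iodine.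

**Step 4.** The most likely failure is re-closure of the γ-hydroxy amide to lactone 6 during work-up, or conjugate addition of the aluminium amide to the alkylidene lactone. The fallback avoids the hydroxy amide. Starting from 6, i-Bu2AlH in CH2Cl2 at −78 °C gives the lactol F6; excess (methoxymethyl)lithium adds to its open form to give the diol F7; MnO2 oxidises only the allylic alcohol to the hydroxy enone F8; and methylation with Me3OBF4 and 1,8-bis(dimethylamino)naphthalene returns the route at 9.

## Further compounds

F1 | step 9 | (4S)-2-methoxy-5-[(2S)-2-methoxy-3-(triisopropylsilyloxy)propyl]-4-methyl-3-(3,4,5-trimethoxyphenyl)cyclopent-2-en-1-one (C5 epimers) | O=C1C(OC)=C(c2cc(OC)c(OC)c(OC)c2)[C@@H](C)C1C[C@H](OC)CO[Si](C(C)C)(C(C)C)C(C)C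
F2 | step 9 | (4R,5R)-5-allyl-2-methoxy-5-[(2S)-2-methoxy-3-(triisopropylsilyloxy)propyl]-4-methyl-3-(3,4,5-trimethoxyphenyl)cyclopent-2-en-1-one | O=C1C(OC)=C(c2cc(OC)c(OC)c(OC)c2)[C@@H](C)[C@@]1(CC=C)C[C@H](OC)CO[Si](C(C)C)(C(C)C)C(C)C
F3 | step 12 | C4 epimer of 19 (equatorial hydroxyl) | C=CC[C@]12C[C@H](OC)[C@@H](O)[C@](OC)(C1=O)[C@H](c1cc(OC)c(OC)c(OC)c1)[C@H]2C
F4 | step 12 | 1-allyl-3,5-dimethoxy-7-methyl-6-(3,4,5-trimethoxyphenyl)bicyclo[3.2.1]octane-4,8-dione (other centres as in 19) | C=CC[C@]12C[C@H](OC)C(=O)[C@](OC)(C1=O)[C@H](c1cc(OC)c(OC)c(OC)c1)[C@H]2C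
F5 | step 7 | dimethyl [(3E,5S)-3-ethylidene-1,5-dimethoxy-2-oxo-6-(triisopropylsilyloxy)hexyl]phosphonate (mixture at C1) | C/C=C(\C[C@H](OC)CO[Si](C(C)C)(C(C)C)C(C)C)C(=O)C(OC)P(=O)(OC)OC
F6 | step 4 | (5S,E)-3-ethylidene-5-{[(triisopropylsilyl)oxy]methyl}tetrahydrofuran-2-ol (anomer mixture) | C/C=C1\C[C@@H](CO[Si](C(C)C)(C(C)C)C(C)C)OC1O
F7 | step 4 | (3E,5S)-3-ethylidene-1-methoxy-6-[(triisopropylsilyl)oxy]hexane-2,5-diol (mixture at C2) | C/C=C(\C[C@H](O)CO[Si](C(C)C)(C(C)C)C(C)C)C(O)COC
F8 | step 4 | (3E,5S)-3-ethylidene-5-hydroxy-1-methoxy-6-[(triisopropylsilyl)oxy]hexan-2-one | C/C=C(\C[C@H](O)CO[Si](C(C)C)(C(C)C)C(C)C)C(=O)COC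
A1 | alternative 1 | 1-(2-bromoallyl)-5-methoxy-7-methyl-6-(3,4,5-trimethoxyphenyl)bicyclo[3.2.1]oct-3-en-8-one | C=C(Br)C[C@]12CC=C[C@](OC)(C1=O)[C@H](c3cc(OC)c(OC)c(OC)c3)[C@H]2C
A2 | alternative 1 | 2-allyl-2-(2-bromoallyl)-5-methoxy-3-methyl-4-(3,4,5-trimethoxyphenyl)-5-vinylcyclopentan-1-one (allyl and vinyl cis) | C=C(Br)C[C@]1(CC=C)C(=O)[C@@](OC)(C=C)[C@H](c2cc(OC)c(OC)c(OC)c2)[C@H]1C
A3 | alternative 2 | cis-fused bicyclo[4.2.0]octan-2-one photoadduct with the silyloxy group on the ring-fusion carbon | C=CC[C@]12C[C@H](OC)CC(=O)[C@@]1(O[Si](C)(C)C(C)(C)C)[C@H](c3cc(OC)c(OC)c(OC)c3)[C@H]2C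
A4 | alternative 2 | (S)-3-allyl-2-(tert-butyldimethylsilyloxy)-5-methoxycyclohex-2-en-1-one | C=CCC1=C(O[Si](C)(C)C(C)(C)C)C(=O)C[C@@H](OC)C1
A5 | alternative 2 | (E)-isoelemicin, (E)-1,2,3-trimethoxy-5-(prop-1-enyl)benzene | C/C=C/c1cc(OC)c(OC)c(OC)c1
A6 | alternative 3 | C4 triethylsilyl ether of 19 | C=CC[C@]12C[C@H](OC)[C@H](O[Si](CC)(CC)CC)[C@](OC)(C1=O)[C@H](c3cc(OC)c(OC)c(OC)c3)[C@H]2C
A7 | alternative 3 | 1-(hexa-1,5-dien-2-yl)-2-methoxy-2-[2,2-dimethoxy-1-(triethylsilyloxy)ethyl]-4-methyl-3-(3,4,5-trimethoxyphenyl)cyclobutan-1-ol (alkenyl and acetal chain cis) | C=CCC(=C)[C@]1(O)[C@H](C)[C@@H](c2cc(OC)c(OC)c(OC)c2)[C@]1(OC)[C@@H](O[Si](CC)(CC)CC)C(OC)OC
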